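The leftover in the noon run is tiny: after 5.00 h only 3.8% of L remains, yet Z holds just 44.9%. L has nearly disappeared, but the chains haven't received most of it.

| flask | L | G | E | temperature | remark | time |
|---|---|---|---|---|---|---|
| noon | 0.017 M | 5.1 mM | 4.8 mol% | 60 °C | run made earlier |  |
| teal | 0.017 M | 5.10 mM | 2.4 mol% | 60 °C |  | 25 h |
| amber | 0.017 M | 5.10 mM | 2.4 mol% | 20 °C |  | 25 h |
| green | 0.017 M | 5.10 mM | 2.4 mol% | 40 °C |  | 25 h |

noon run (percent of the L charged)

| time / h | Z / % | L / % |
|---|---|---|
| 0.417 | 11.1 | 69.2 |
| 0.667 | 17.3 | 54.8 |
| 1.00 | 25.0 | 40.6 |
| 1.33 | 29.5 | 31.9 |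
| 2.00 | 36.4 | 19.2 |
| 3.00 | 40.7 | 9.8 |
| 5.00 | 44.9 | 3.8 |

(readings scatter by 0.5 percentage points)

- a species is counted by the L in it: one Q counts as two
- candidate steps: L + E -> D + Z; L + D -> Z + D; D + G -> X; L -> J; 2 L -> Q
- the earlier runs do not show what temperature does; that part of a forecast is a guess
- no earlier run changes the charge of E; that part of a forecast is a guess

- the best flask by amount of Z, in percent of the L charged; "all alike" if 1.5 percentage points covers them all (teal / amber / green / all alike)
- amount of Z at the end, in percent of the L charged, teal
- amount of Z at the end, in percent of the L charged, amber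
- amount of Z at the end, in percent of the L charged, green

Subtraction clears this up. The other 51.3% of the charge has left L without entering Z, so I look for it in the candidate products J and Q. I therefore split the question in two: what share of the lost L becomes Z, and how much L is lost by the end? I call the first s, the Z share of lost L, which is the selectivity for Z:

s = c(Z) / (charge − c(L)) = 44.9% / 96.2% = 46.7%

My estimate for a flask is then:

c(Z) ≈ s × (charge − c(L))

This s is a reading at noon's E and temperature, so on the new flasks it is only a yardstick. A flask that finished on this share would hold 46.7% of the charge as Z, and I put no number on the halved E or on the cooling, which are guesses.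

The forecast names green as best, with 29% for teal, 30% for amber and 35% for green. For amber it warns that “L may be unfinished at 25 h”. On my share, its amber figure needs 64.3% of L gone.

The flask gives teal 29.1%, amber 18.3% and green 39.6%, so green is best. Amber lies 12 percentage points below the forecast.

    L + E → D + Z (k = 38.0 /M/h, Ea = 68.0 kJ/mol)
    L + D → Z + D, rate k2*[D]*[L] (k = 180 /M/h, Ea = 58.0 kJ/mol)
    D + G → X (k = 6.30 /M/h, Ea = 82.0 kJ/mol)
    L → J (k = 0.0160 /h, Ea = 115 kJ/mol)
    2 L → Q (k = 3.00 /M/h, Ea = 62.0 kJ/mol)
    (constants at 40 °C)

Amber has lost 47.8% of its L at 25.0 h, less than the forecast's figure needs. My share gives 22.3% there, still above what amber holds. Part of amber's low Z comes from the reading at this time rather than at 250 h, together with the reaction of two L to Q: read later, amber holds 52.3%, and without the step to Q it holds 23.5% at the asked time.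

Amber read at 4.0 d has 13.5% of its L left, so s gives 40.4%. The computed value is 43.4%.

(Readings and results stem from a simulated flask on assumed constants.)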